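**Plan**

Numbering used throughout: ring C1 (CH carrying the side chain), C2 (CH2), C3–C4 (epoxide, CH3 on C4), C5 and C6 (CH–O); side chain C7(=CH2), C8 (CH–O), C9, C10–C11 (dimethyloxirane).
Retrosynthesis: the three angelates and the two epoxide oxygens come off first (C10–C11 by Shi epoxidation, C3–C4 by hydroxyl-directed epoxidation), then C8–C9 (allylboration) and C7=CH2 (α-methylenation), which leaves a 5-(2-silyloxyethyl)-2-methylcyclohex-2-enone.
The six-membered ring is then cut at C1–C6 and C3–C4 together. The oxygen on C5 lies between C4 and C6, so a C5 ketone makes both neighbours nucleophilic; the oxygen on C3 stands 1,3 to C1, so C1–C2–C3 is an enal. The two three-carbon halves are a β-ketoester and an enal.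
Forward: enal by cross-metathesis, amine-catalysed Michael/aldol condensation to close the carbocycle, C6–O (enolate hydroxylation, Mitsunobu inversion with angelic acid), C5–OH, ring epoxide, side chain built from the C1 arm, last ester, side-chain epoxide.
Stereochemistry: C1 from the prolinol silyl ether catalyst; C6, C5 and C3/C4 relayed from C1 by substrate control; C8 and C10 by reagent control.

Key step: step 3

Remark: the catalyst and reagent enantiomers named below are assigned from the accepted transition-state models (attack anti to the shielding group of the iminium ion; chair allylboration from the (+)-α-pinene-derived borane; spiro dioxirane model), not from a checked literature example; each is available in both enantiomeric forms.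

**Route**

Step 1
Reactants: 1 but-3-en-1-ol
Product: 2 tert-butyl(but-3-en-1-yloxy)diphenylsilane
Conditions: TBDPSCl, imidazole, DCM, 0 °C to rt
Reagents that add atoms: tert-butyl(chloro)diphenylsilane, CC(C)(C)[Si](Cl)(c1ccccc1)c1ccccc1
Why: Imidazole-promoted silylation of a primary alcohol; the TBDPS ether is chosen because it should survive the hot acid of step 3.

Step 2
Reactants: 2 tert-butyl(but-3-en-1-yloxy)diphenylsilane; 3 (E)-but-2-enal (crotonaldehyde, excess)
Product: 4 (E)-5-[(tert-butyldiphenylsilyl)oxy]pent-2-enal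
Conditions: second-generation Grubbs catalyst (3 mol%), DCM, 40 °C
Reagents that add atoms: none
Why: Olefin cross-metathesis of a terminal alkene with an enal should give the E-enal with loss of propene.

Step 3
Reactants: 4 (E)-5-[(tert-butyldiphenylsilyl)oxy]pent-2-enal; 5 tert-butyl 3-oxopentanoate
Product: 8 (5R)-5-{2-[(tert-butyldiphenylsilyl)oxy]ethyl}-2-methylcyclohex-2-en-1-one, via Michael adduct 6 (not isolated), via cyclohexenone tert-butyl ester 7 (not isolated)
Conditions: (R)-2-{bis[3,5-bis(trifluoromethyl)phenyl][(trimethylsilyl)oxy]methyl}pyrrolidine (10 mol%), toluene, rt; then TsOH·H2O (20 mol%), toluene, 80 °C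
Reagents that add atoms: none
Why: The secondary amine condenses with enal 4 to an E,s-trans iminium ion, one face of which is shielded by the diaryl(silyloxy)methyl group, so the doubly activated carbon of 5 (future C6) adds to the β-carbon (future C1) from the open face and sets C1 as R (first bond, C1–C6). After hydrolysis, the aldehyde carbon (C3) is attacked under acid by the enol of the propanoyl ketone through its CH2 carbon (future C4) in a 6-(enolendo)-exo-trig aldol closure (second bond, C3–C4); loss of water gives the conjugated C3=C4 alkene, and the tert-butyl ester leaves as 2-methylpropene and CO2. The closest known reaction type is the amine-catalysed domino Michael/aldol condensation of β-ketoesters with enals to 5-substituted cyclohex-2-enones, a Robinson-type [3+3] annulation. C1 is the only new stereocenter that survives and is under catalyst control; the centres formed at C6 and C3 are cleared by decarboxylation and dehydration. The step needs 1,4- over 1,2-addition (secured by iminium activation), Michael addition through the carbon between the two carbonyls (secured by its acidity), and ring closure through the propanoyl CH2 (the only enolisable position that gives a six-membered ring).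

Step 4
Reactants: 8 (5R)-5-{2-[(tert-butyldiphenylsilyl)oxy]ethyl}-2-methylcyclohex-2-en-1-one
Product: 10 (5R,6R)-5-{2-[(tert-butyldiphenylsilyl)oxy]ethyl}-6-hydroxy-2-methylcyclohex-2-en-1-one, via potassium dienolate 9 (not isolated)
Conditions: KHMDS, THF, −78 °C; 2-(phenylsulfonyl)-3-phenyloxaziridine, −78 °C; AcOH quench
Reagents that add atoms: 2-(phenylsulfonyl)-3-phenyloxaziridine, O=S(=O)(c1ccccc1)N1OC1c1ccccc1
Why: Kinetic deprotonation at the only α′ position (C6) gives the cross-conjugated dienolate, and oxygen transfer from the N-sulfonyloxaziridine (enolate hydroxylation) should occur anti to the C1 substituent, giving the alcohol trans to the side chain.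

Step 5
Reactants: 10 (5R,6R)-5-{2-[(tert-butyldiphenylsilyl)oxy]ethyl}-6-hydroxy-2-methylcyclohex-2-en-1-one; 11 angelic acid, (2Z)-2-methylbut-2-enoic acid
Product: 12 (1S,6R)-6-{2-[(tert-butyldiphenylsilyl)oxy]ethyl}-3-methyl-2-oxocyclohex-3-en-1-yl (2Z)-2-methylbut-2-enoate (ester cis to the side chain)
Conditions: PPh3, DIAD, toluene, 0 °C to rt
Reagents that add atoms: none
Why: Mitsunobu esterification displaces the alkoxyphosphonium group by SN2 (accelerated by the adjacent carbonyl), so C6 is inverted and the ester should end up cis to the C1 substituent; the neutral conditions should leave the Z double bond of the angelate untouched.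

Step 6
Reactants: 12 (1S,6R)-6-{2-[(tert-butyldiphenylsilyl)oxy]ethyl}-3-methyl-2-oxocyclohex-3-en-1-yl (2Z)-2-methylbut-2-enoate
Product: 13 (1S,2R,6R)-6-{2-[(tert-butyldiphenylsilyl)oxy]ethyl}-2-hydroxy-3-methylcyclohex-3-en-1-yl (2Z)-2-methylbut-2-enoate (C5–OH, C6 ester and side chain all cis)
Conditions: NaBH4, CeCl3·7H2O, MeOH, −78 °C
Reagents that add atoms: none
Why: Luche 1,2-reduction; hydride should enter anti to the axial C6–O bond (polar Felkin–Anh) and anti to the C1 substituent, which places the C5 hydroxyl cis to both.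

Step 7
Reactants: 13 (1S,2R,6R)-6-{2-[(tert-butyldiphenylsilyl)oxy]ethyl}-2-hydroxy-3-methylcyclohex-3-en-1-yl (2Z)-2-methylbut-2-enoate
Product: 14 4-{2-[(tert-butyldiphenylsilyl)oxy]ethyl}-2-hydroxy-1-methyl-7-oxabicyclo[4.1.0]heptan-3-yl (2Z)-2-methylbut-2-enoate, all-cis (C5–OH, C6 ester, epoxide oxygen and side chain on one face)
Conditions: VO(acac)2 (5 mol%), t-BuOOH (decane), DCM, 0 °C to rt
Reagents that add atoms: tert-butyl hydroperoxide, CC(C)(C)OO
Why: Vanadium-catalysed hydroxyl-directed epoxidation of the cyclic allylic alcohol delivers oxygen to the face of the C5 hydroxyl, so the C3–C4 epoxide should form cis to it; the electron-poor angelate double bond does not react.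

Step 8
Reactants: 14 all-cis epoxy alcohol; 11 angelic acid
Product: 15 4-{2-[(tert-butyldiphenylsilyl)oxy]ethyl}-1-methyl-7-oxabicyclo[4.1.0]heptane-2,3-diyl bis[(2Z)-2-methylbut-2-enoate], all-cis
Conditions: 11, 2,4,6-trichlorobenzoyl chloride, Et3N, toluene, rt; then 14, toluene, 75 °C
Reagents that add atoms: none
Why: Yamaguchi-type mixed-anhydride acylation without a nucleophilic catalyst is the standard way to make angelates without Z to E isomerisation; a C6 to C5 acyl shift in 14 is harmless because both positions end as angelates.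

Step 9
Reactants: 15 all-cis bis-angelate silyl ether
Product: 16 4-(2-hydroxyethyl)-1-methyl-7-oxabicyclo[4.1.0]heptane-2,3-diyl bis[(2Z)-2-methylbut-2-enoate], all-cis
Conditions: TBAF, AcOH, THF, rt
Reagents that add atoms: none
Why: Fluoride cleavage of the Si–O bond, buffered with acetic acid so that the esters and the epoxide should survive.

Step 10
Reactants: 16 primary alcohol
Product: 17 1-methyl-4-(2-oxoethyl)-7-oxabicyclo[4.1.0]heptane-2,3-diyl bis[(2Z)-2-methylbut-2-enoate], all-cis
Conditions: Dess–Martin periodinane, NaHCO3, DCM, 0 °C to rt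
Reagents that add atoms: none
Why: Buffered Dess–Martin oxidation of a primary alcohol to the aldehyde; the nearest stereocenter (C1) is β to the new carbonyl and cannot epimerise.

Step 11
Reactants: 17 aldehyde
Product: 18 1-methyl-4-(3-oxoprop-1-en-2-yl)-7-oxabicyclo[4.1.0]heptane-2,3-diyl bis[(2Z)-2-methylbut-2-enoate], all-cis
Conditions: 37% aq. CH2O, pyrrolidine (10 mol%), EtCO2H (10 mol%), i-PrOH, 45 °C
Reagents that add atoms: formaldehyde, C=O
Why: Amine-catalysed Mannich condensation and elimination (α-methylenation of an aldehyde) installs the C7=CH2 group under mild, nearly neutral conditions.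

Step 12
Reactants: 18 2-substituted acrolein
Product: 20 4-[(3S)-3-hydroxyhexa-1,5-dien-2-yl]-1-methyl-7-oxabicyclo[4.1.0]heptane-2,3-diyl bis[(2Z)-2-methylbut-2-enoate] (all-cis ring), via borinate ester 19 (not isolated)
Conditions: (−)-Ipc2B(allyl) (from (+)-α-pinene), Et2O, −78 °C; then pH 7 buffer, 30% H2O2, MeOH, 0 °C
Reagents that add atoms: (−)-B-allyldiisopinocampheylborane, C=CCB([C@@H]1C[C@@H]2C[C@H]([C@H]1C)C2(C)C)[C@@H]1C[C@@H]2C[C@H]([C@H]1C)C2(C)C
Why: Asymmetric allylboration through a chair six-membered transition state; the reagent should deliver allyl to the Si face of the aldehyde and set C8 as S under reagent control, and esters are inert at −78 °C.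

Step 13
Reactants: 20 homoallylic alcohol
Product: 21 4-[(3S)-3-hydroxy-6-methylhepta-1,5-dien-2-yl]-1-methyl-7-oxabicyclo[4.1.0]heptane-2,3-diyl bis[(2Z)-2-methylbut-2-enoate] (all-cis ring)
Conditions: second-generation Grubbs catalyst (5 mol%), 2-methylbut-2-ene/DCM, 40 °C
Reagents that add atoms: 2-methylbut-2-ene, CC=C(C)C
Why: Cross-metathesis with 2-methylbut-2-ene converts the monosubstituted alkene into the prenyl group; the 1,1-disubstituted C7=CH2 and the trisubstituted angelate alkenes should not take part.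

Step 14
Reactants: 21 prenyl alcohol; 11 angelic acid
Product: 22 (3S)-2-[all-cis 2,3-bis{[(2Z)-2-methylbut-2-enoyl]oxy}-1-methyl-7-oxabicyclo[4.1.0]heptan-4-yl]-6-methylhepta-1,5-dien-3-yl (2Z)-2-methylbut-2-enoate
Conditions: 11, 2,4,6-trichlorobenzoyl chloride, Et3N, toluene, rt; then 21, toluene, 60 °C
Reagents that add atoms: none
Why: Same mixed-anhydride angeloylation as step 8, here on the less hindered allylic C8 hydroxyl.

Step 15
Reactants: 22 tris-angelate diene
Product: 23 CNP0258231.4, the target; (1R,3R,4R,5S,6S,8S,10R) in the numbering of the plan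
Conditions: D-fructose-derived Shi ketone (30 mol%), Oxone (2KHSO5·KHSO4·K2SO4), K2CO3, Bu4NHSO4, MeCN/dimethoxymethane/aq. Na2B4O7 buffer (pH 10.5), 0 °C
Reagents that add atoms: potassium peroxymonosulfate (active component of Oxone), OOS(=O)(=O)[O-].[K+]
Why: Shi epoxidation; the chiral dioxirane transfers oxygen through a spiro transition state to the electron-rich trisubstituted C10=C11 alkene and should set C10 as R under reagent control, while the 1,1-disubstituted allylic-ester alkene and the electron-poor angelates react much more slowly.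

**Compound list**

1 | but-3-en-1-ol | C=CCCO | starting material
2 | tert-butyl(but-3-en-1-yloxy)diphenylsilane | C=CCCO[Si](c1ccccc1)(c1ccccc1)C(C)(C)C | intermediate
3 | (E)-but-2-enal | C/C=C/C=O | starting material
4 | (E)-5-[(tert-butyldiphenylsilyl)oxy]pent-2-enal | O=C/C=C/CCO[Si](c1ccccc1)(c1ccccc1)C(C)(C)C | intermediate
5 | tert-butyl 3-oxopentanoate | CCC(=O)CC(=O)OC(C)(C)C | starting material
6 | tert-butyl (3S)-3-{2-[(tert-butyldiphenylsilyl)oxy]ethyl}-5-oxo-2-propanoylpentanoate (C2 epimers) | CCC(=O)C(C(=O)OC(C)(C)C)[C@H](CC=O)CCO[Si](c1ccccc1)(c1ccccc1)C(C)(C)C | intermediate (not isolated)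
7 | tert-butyl (6R)-6-{2-[(tert-butyldiphenylsilyl)oxy]ethyl}-3-methyl-2-oxocyclohex-3-ene-1-carboxylate (C1 epimers) | CC1=CC[C@H](CCO[Si](c2ccccc2)(c2ccccc2)C(C)(C)C)C(C(=O)OC(C)(C)C)C1=O | intermediate (not isolated)
8 | (5R)-5-{2-[(tert-butyldiphenylsilyl)oxy]ethyl}-2-methylcyclohex-2-en-1-one | CC1=CC[C@H](CCO[Si](c2ccccc2)(c2ccccc2)C(C)(C)C)CC1=O | intermediate
9 | potassium (3R)-3-{2-[(tert-butyldiphenylsilyl)oxy]ethyl}-6-methylcyclohexa-1,5-dien-1-olate | CC1=CC[C@H](CCO[Si](c2ccccc2)(c2ccccc2)C(C)(C)C)C=C1[O-].[K+] | intermediate (not isolated)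
10 | (5R,6R)-5-{2-[(tert-butyldiphenylsilyl)oxy]ethyl}-6-hydroxy-2-methylcyclohex-2-en-1-one | CC1=CC[C@H](CCO[Si](c2ccccc2)(c2ccccc2)C(C)(C)C)[C@@H](O)C1=O | intermediate
11 | angelic acid, (2Z)-2-methylbut-2-enoic acid | C/C=C(/C)C(=O)O | starting material
12 | (1S,6R)-6-{2-[(tert-butyldiphenylsilyl)oxy]ethyl}-3-methyl-2-oxocyclohex-3-en-1-yl (2Z)-2-methylbut-2-enoate | CC1=CC[C@H](CCO[Si](c2ccccc2)(c2ccccc2)C(C)(C)C)[C@H](OC(=O)/C(C)=C\C)C1=O | intermediate
13 | (1S,2R,6R)-6-{2-[(tert-butyldiphenylsilyl)oxy]ethyl}-2-hydroxy-3-methylcyclohex-3-en-1-yl (2Z)-2-methylbut-2-enoate | CC1=CC[C@H](CCO[Si](c2ccccc2)(c2ccccc2)C(C)(C)C)[C@H](OC(=O)/C(C)=C\C)[C@@H]1O | intermediate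
14 | 4-{2-[(tert-butyldiphenylsilyl)oxy]ethyl}-2-hydroxy-1-methyl-7-oxabicyclo[4.1.0]heptan-3-yl (2Z)-2-methylbut-2-enoate, all-cis | CC(C)(C)[Si](c1ccccc1)(c1ccccc1)OCC[C@H]1C[C@H]2O[C@@]2(C)[C@@H](O)[C@H]1OC(=O)/C(C)=C\C | intermediate
15 | 4-{2-[(tert-butyldiphenylsilyl)oxy]ethyl}-1-methyl-7-oxabicyclo[4.1.0]heptane-2,3-diyl bis[(2Z)-2-methylbut-2-enoate], all-cis | CC(C)(C)[Si](c1ccccc1)(c1ccccc1)OCC[C@H]1C[C@H]2O[C@@]2(C)[C@@H](OC(=O)/C(C)=C\C)[C@H]1OC(=O)/C(C)=C\C | intermediate
16 | 4-(2-hydroxyethyl)-1-methyl-7-oxabicyclo[4.1.0]heptane-2,3-diyl bis[(2Z)-2-methylbut-2-enoate], all-cis | OCC[C@H]1C[C@H]2O[C@@]2(C)[C@@H](OC(=O)/C(C)=C\C)[C@H]1OC(=O)/C(C)=C\C | intermediate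
17 | 1-methyl-4-(2-oxoethyl)-7-oxabicyclo[4.1.0]heptane-2,3-diyl bis[(2Z)-2-methylbut-2-enoate], all-cis | O=CC[C@H]1C[C@H]2O[C@@]2(C)[C@@H](OC(=O)/C(C)=C\C)[C@H]1OC(=O)/C(C)=C\C | intermediate
18 | 1-methyl-4-(3-oxoprop-1-en-2-yl)-7-oxabicyclo[4.1.0]heptane-2,3-diyl bis[(2Z)-2-methylbut-2-enoate], all-cis | C=C(C=O)[C@H]1C[C@H]2O[C@@]2(C)[C@@H](OC(=O)/C(C)=C\C)[C@H]1OC(=O)/C(C)=C\C | intermediate
19 | diisopinocampheylborinate of alcohol 20 | C=C([C@H](CC=C)OB([C@@H]1C[C@@H]2C[C@H]([C@H]1C)C2(C)C)[C@@H]1C[C@@H]2C[C@H]([C@H]1C)C2(C)C)[C@H]1C[C@H]2O[C@@]2(C)[C@@H](OC(=O)/C(C)=C\C)[C@H]1OC(=O)/C(C)=C\C | intermediate (not isolated)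
20 | 4-[(3S)-3-hydroxyhexa-1,5-dien-2-yl]-1-methyl-7-oxabicyclo[4.1.0]heptane-2,3-diyl bis[(2Z)-2-methylbut-2-enoate], all-cis ring | C=C([C@H](CC=C)O)[C@H]1C[C@H]2O[C@@]2(C)[C@@H](OC(=O)/C(C)=C\C)[C@H]1OC(=O)/C(C)=C\C | intermediate
21 | 4-[(3S)-3-hydroxy-6-methylhepta-1,5-dien-2-yl]-1-methyl-7-oxabicyclo[4.1.0]heptane-2,3-diyl bis[(2Z)-2-methylbut-2-enoate], all-cis ring | C=C([C@H](CC=C(C)C)O)[C@H]1C[C@H]2O[C@@]2(C)[C@@H](OC(=O)/C(C)=C\C)[C@H]1OC(=O)/C(C)=C\C | intermediate
22 | (3S)-2-[all-cis 2,3-bis{[(2Z)-2-methylbut-2-enoyl]oxy}-1-methyl-7-oxabicyclo[4.1.0]heptan-4-yl]-6-methylhepta-1,5-dien-3-yl (2Z)-2-methylbut-2-enoate | C=C([C@H](CC=C(C)C)OC(=O)/C(C)=C\C)[C@H]1C[C@H]2O[C@@]2(C)[C@@H](OC(=O)/C(C)=C\C)[C@H]1OC(=O)/C(C)=C\C | intermediate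
23 | CNP0258231.4 | C=C([C@H](C[C@H]1OC1(C)C)OC(=O)/C(C)=C\C)[C@H]1C[C@H]2O[C@@]2(C)[C@@H](OC(=O)/C(C)=C\C)[C@H]1OC(=O)/C(C)=C\C | target

**Summary**

Total step count: 15. Longest linear sequence: 15 steps (1 to 23).

Steps most likely to fail:

Step 5. The alkoxyphosphonium ion of the equatorial α-ketol must be attacked from the hindered axial direction; displacement may be slow, so that elimination towards the dienone and its phenol tautomer, or acylation with retention, competes. The fallback sets out from 10 and returns at 15, and inverts C6 by oxidation and reduction instead of by substitution. The C6 hydroxyl of 10 is capped as the triethylsilyl ether F1 (TESCl, imidazole). Luche reduction should give the C5 alcohol F2 (hydride anti to the C1 substituent). VO(acac)2 and t-BuOOH should give the epoxy alcohol F3, and the C5 hydroxyl is angeloylated as in step 8 to the ester F4. HF·pyridine removes only the triethylsilyl group to give the trans C6 alcohol F5, and Dess–Martin oxidation gives the C6 ketone F6. NaBH4 at low temperature must approach from the face opposite the C5 ester, the epoxide oxygen and the C1 substituent, and should give the all-cis C6 alcohol F7. Angeloylation as in step 8 then gives 15.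

Step 8. The C5 hydroxyl is wedged between the quaternary epoxide carbon and the C6 ester; acylation by the mixed anhydride may be too slow at the temperature that the epoxide and the Z double bond tolerate, with Z to E isomerisation or chloride opening of the epoxide as the result. The fallback sets out from 14 and returns at 15, and builds the angelate on the molecule. The free hydroxyl of 14 is esterified with 2-[bis(2,2,2-trifluoroethoxy)phosphoryl]propanoic acid (DCC, DMAP, DCM) to the phosphonate ester F8. A Still–Gennari olefination with acetaldehyde (KHMDS, 18-crown-6, THF, −78 °C) should then give the Z-2-methylbut-2-enoate, that is 15. If the angelate of 14 has shifted between C5 and C6, both isomers converge on 15.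

Step 3. Aldol closure through the propanoyl CH2 is slower than through a methyl ketone; the Michael adduct may revert (loss of enantiopurity) or the acid may attack the silyl ether before cyclisation and decarboxylation are complete. The fallback sets out from 4 and returns at 8; it keeps the same two-bond ring closure but brings in the C4 methyl afterwards. Enal 4 and tert-butyl 3-oxobutanoate under the same amine catalyst and acid treatment should give, through the Michael adduct F9 and the cyclohexenone ester F10, the enone F11. α-Iodination (I2, pyridine, DCM) gives the iodoenone F12, and Suzuki methylation (MeB(OH)2, Pd(dppf)Cl2, K3PO4, dioxane/H2O) gives 8.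

Further compounds
F1 | step 5 | (5R,6R)-5-{2-[(tert-butyldiphenylsilyl)oxy]ethyl}-2-methyl-6-[(triethylsilyl)oxy]cyclohex-2-en-1-one | CC1=CC[C@H](CCO[Si](c2ccccc2)(c2ccccc2)C(C)(C)C)[C@@H](O[Si](CC)(CC)CC)C1=O
F2 | step 5 | C5 alcohol of F1, hydroxyl cis to the side chain and trans to the silyloxy group | CC1=CC[C@H](CCO[Si](c2ccccc2)(c2ccccc2)C(C)(C)C)[C@@H](O[Si](CC)(CC)CC)[C@@H]1O
F3 | step 5 | 3,4-epoxide of F2, epoxide oxygen cis to the C5 hydroxyl | CC(C)(C)[Si](c1ccccc1)(c1ccccc1)OCC[C@H]1C[C@H]2O[C@@]2(C)[C@@H](O)[C@@H]1O[Si](CC)(CC)CC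
F4 | step 5 | C5 (2Z)-2-methylbut-2-enoate of F3 | CC(C)(C)[Si](c1ccccc1)(c1ccccc1)OCC[C@H]1C[C@H]2O[C@@]2(C)[C@@H](OC(=O)/C(C)=C\C)[C@@H]1O[Si](CC)(CC)CC
F5 | step 5 | C6 alcohol from F4, hydroxyl trans to the side chain | CC(C)(C)[Si](c1ccccc1)(c1ccccc1)OCC[C@H]1C[C@H]2O[C@@]2(C)[C@@H](OC(=O)/C(C)=C\C)[C@@H]1O
F6 | step 5 | C6 ketone from F5 | CC(C)(C)[Si](c1ccccc1)(c1ccccc1)OCC[C@H]1C[C@H]2O[C@@]2(C)[C@@H](OC(=O)/C(C)=C\C)C1=O
F7 | step 5 | all-cis C6 alcohol from F6 (C5 angelate, C6 hydroxyl) | CC(C)(C)[Si](c1ccccc1)(c1ccccc1)OCC[C@H]1C[C@H]2O[C@@]2(C)[C@@H](OC(=O)/C(C)=C\C)[C@H]1O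
F8 | step 8 | C5 2-[bis(2,2,2-trifluoroethoxy)phosphoryl]propanoate of 14 | CC(C)(C)[Si](c1ccccc1)(c1ccccc1)OCC[C@H]1C[C@H]2O[C@@]2(C)[C@@H](OC(=O)C(C)P(=O)(OCC(F)(F)F)OCC(F)(F)F)[C@H]1OC(=O)/C(C)=C\C
F9 | step 3 | tert-butyl (3S)-2-acetyl-3-{2-[(tert-butyldiphenylsilyl)oxy]ethyl}-5-oxopentanoate | CC(=O)C(C(=O)OC(C)(C)C)[C@H](CC=O)CCO[Si](c1ccccc1)(c1ccccc1)C(C)(C)C
F10 | step 3 | tert-butyl (6R)-6-{2-[(tert-butyldiphenylsilyl)oxy]ethyl}-2-oxocyclohex-3-ene-1-carboxylate | O=C1C=CC[C@H](CCO[Si](c2ccccc2)(c2ccccc2)C(C)(C)C)C1C(=O)OC(C)(C)C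
F11 | step 3 | (5R)-5-{2-[(tert-butyldiphenylsilyl)oxy]ethyl}cyclohex-2-en-1-one | O=C1C=CC[C@H](CCO[Si](c2ccccc2)(c2ccccc2)C(C)(C)C)C1
F12 | step 3 | (5R)-5-{2-[(tert-butyldiphenylsilyl)oxy]ethyl}-2-iodocyclohex-2-en-1-one | O=C1C(I)=CC[C@H](CCO[Si](c2ccccc2)(c2ccccc2)C(C)(C)C)C1
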